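**Assumption:** xanthogalenol has no stereocentres, so "single enantiomer" does not apply; the only stereo-element is the (E)-enone, set in step 4. Compounds 1 and 7 are taken as catalogue items (7 is otherwise one MOMCl step from 4-hydroxybenzaldehyde).

## Retrosynthetic overview

1. No rings are formed; both aromatic rings come intact from starting materials.
2. Remove the two MOM ethers (one on each ring) to reveal the bis-MOM chalcone.
3. Disconnect the enone Cα=Cβ bond (Claisen–Schmidt) into a prenylated acetophenone and 4-(methoxymethoxy)benzaldehyde.
4. Trace the C-prenyl group back to an aryl prenyl ether (Claisen–Cope, "para-Claisen"). Either free ring position gives the target after deprotection, because the two OH groups flanking the acyl group become equivalent.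
5. The ether comes from mono-MOM protection and O-prenylation of symmetric 2',6'-dihydroxy-4'-methoxyacetophenone.

## Route

**Step 1**
Reactants: 1, 2',6'-dihydroxy-4'-methoxyacetophenone; 2, chloromethyl methyl ether (MOMCl)
Product: 3, 1-[2-hydroxy-4-methoxy-6-(methoxymethoxy)phenyl]ethan-1-one
Conditions: MOMCl (1.1 equiv), iPr2NEt (1.5 equiv), CH2Cl2, 0 °C → rt
Reagents that add atoms: MOMCl, COCCl
Why: O-alkylation (MOM protection) of a symmetric diol, so either OH gives the same product; the remaining OH is locked in a strong hydrogen bond to the ketone and resists a second alkylation with amine base.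

**Step 2**
Reactants: 3; 4, prenyl bromide (1-bromo-3-methylbut-2-ene)
Product: 5, 1-[4-methoxy-2-(methoxymethoxy)-6-(3-methylbut-2-en-1-yloxy)phenyl]ethan-1-one
Conditions: prenyl bromide (1.5 equiv), K2CO3 (3 equiv), DMF, rt → 50 °C
Reagents that add atoms: prenyl bromide, CC(C)=CCBr
Why: Williamson ether synthesis; carbonate in DMF deprotonates the chelated phenol and the phenoxide attacks the primary allylic bromide by SN2, while the MOM ether and ketone are inert.

**Step 3**
Reactants: 5
Product: 6, 1-[6-hydroxy-4-methoxy-2-(methoxymethoxy)-3-(3-methylbut-2-en-1-yl)phenyl]ethan-1-one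
Conditions: PhNEt2, 200 °C, Ar, 2–4 h
Reagents that add atoms: none
Why: Aromatic Claisen rearrangement followed by Cope rearrangement (para-Claisen); the crowded 1,1-dimethylallyl dienone formed at the ortho carbon relays to the para carbon and re-aromatises as the normal prenyl phenol, and the basic amine solvent suppresses acid-catalysed chroman formation and MOM loss.

**Step 4**
Reactants: 6; 7, 4-(methoxymethoxy)benzaldehyde
Product: 8, (E)-1-[6-hydroxy-4-methoxy-2-(methoxymethoxy)-3-(3-methylbut-2-en-1-yl)phenyl]-3-[4-(methoxymethoxy)phenyl]prop-2-en-1-one
Conditions: 7 (1.2 equiv), KOH (50% aq, excess), EtOH, rt, 24–48 h; cold work-up to pH 6–7 (NH4Cl)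
Reagents that add atoms: none (all new atoms come from reactant 7)
Why: Claisen–Schmidt condensation with a non-enolisable aldehyde; E1cB dehydration gives the thermodynamic (E)-enone, the 2'-phenoxide stays open-chain in strong base, and MOM ethers and the prenyl group are base-stable.

**Step 5**
Reactants: 8
Product: 9, xanthogalenol, (E)-1-[2,6-dihydroxy-4-methoxy-3-(3-methylbut-2-en-1-yl)phenyl]-3-(4-hydroxyphenyl)prop-2-en-1-one
Conditions: 3 M aq HCl/MeOH (about 1:5), 40–50 °C, 30–90 min with TLC control; pour onto ice-water, extract with EtOAc
Reagents that add atoms: none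
Why: Acid-catalysed acetal hydrolysis removes both MOM groups; short, mild exposure leaves the (E)-enone and prenyl alkene intact and limits flavanone or chroman formation.

## Compound list

1 | 2',6'-dihydroxy-4'-methoxyacetophenone | CC(=O)c1c(O)cc(OC)cc1O | starting material
2 | chloromethyl methyl ether (MOMCl) | COCCl | starting material (reagent)
3 | 1-[2-hydroxy-4-methoxy-6-(methoxymethoxy)phenyl]ethan-1-one | CC(=O)c1c(O)cc(OC)cc1OCOC | intermediate
4 | prenyl bromide | CC(C)=CCBr | starting material (reagent)
5 | 1-[4-methoxy-2-(methoxymethoxy)-6-(3-methylbut-2-en-1-yloxy)phenyl]ethan-1-one | CC(=O)c1c(OCC=C(C)C)cc(OC)cc1OCOC | intermediate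
6 | 1-[6-hydroxy-4-methoxy-2-(methoxymethoxy)-3-(3-methylbut-2-en-1-yl)phenyl]ethan-1-one | CC(=O)c1c(O)cc(OC)c(CC=C(C)C)c1OCOC | intermediate
7 | 4-(methoxymethoxy)benzaldehyde | COCOc1ccc(C=O)cc1 | starting material
8 | (E)-1-[6-hydroxy-4-methoxy-2-(methoxymethoxy)-3-(3-methylbut-2-en-1-yl)phenyl]-3-[4-(methoxymethoxy)phenyl]prop-2-en-1-one | COCOc1ccc(/C=C/C(=O)c2c(O)cc(OC)c(CC=C(C)C)c2OCOC)cc1 | intermediate
9 | xanthogalenol | COc1cc(O)c(C(=O)/C=C/c2ccc(O)cc2)c(O)c1CC=C(C)C | target

## Summary

Total steps: 5. Longest linear sequence: 5 (fully linear from 1; 7 enters at step 4).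

Three steps most likely to fail, with fallbacks:

1. **Step 3 (Claisen–Cope).** Risks are the reverse-prenyl (1,1-dimethylallyl) ortho product, de-prenylation, or chroman formation. Fallback: O-allylate 3 instead, run a clean ortho-Claisen to the C-allyl phenol, then convert allyl to prenyl by cross-metathesis with 2-methyl-2-butene (Grubbs II). The ortho position is acceptable because both free ring positions lead to the same target.
2. **Step 5 (acidic MOM removal).** The 2',6'-dihydroxychalcone can close to the flavanone, or the prenyl group can cyclise onto the adjacent OH. Fallback: replace both MOM groups with TBS ethers, form the enone by a low-temperature lithium-enolate aldol (LiHMDS) and dehydration (MsCl/Et3N), then deprotect under non-acidic fluoride conditions (TBAF/AcOH).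
3. **Step 4 (Claisen–Schmidt).** The di-ortho-substituted, phenoxide-deactivated ketone may react slowly. Fallback: cap the free OH of 6 as a second MOM ether (NaH, MOMCl) so the fully protected ketone condenses faster, then remove three MOM groups in the last step.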